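Sunday's product reaches 14.4% in the first 1.00 min but gains 2 percentage points in the last minute, with 59.5% of the starting material still unused, so I look at the catalyst. One spent catalyst counts as two, so a spent catalyst percentage times the starting material charge is the catalyst lost.

| setting | Saturday's | Tuesday's | Sunday's | flask |
|---|---|---|---|---|
| starting material | 0.042 M | 0.17 M | 0.083 M | 0.083 M |
| coupling partner | 0.0498 M | 0.0498 M | 0.0498 M | 0.0498 M |
| free catalyst | 5.8 mM | 5.8 mM | 8.7 mM | 5.8 mM |
| remark | run made earlier | run made earlier | run made earlier |  |
| time |  |  |  | 5.0 min |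

| run | time / min | product / % | starting material / % | spent catalyst / % |
|---|---|---|---|---|
| Saturday's | 0.417 | 7.8 | 83.4 | 2.5 |
| Saturday's | 0.833 | 15.9 | 73.2 | 4.3 |
| Saturday's | 1.33 | 24.5 | 65.2 | 6.2 |
| Saturday's | 2.50 | 36.5 | 52.4 | 8.2 |
| Saturday's | 5.00 | 50.6 | 36.9 | 10.3 |
| Tuesday's | 1.00 | 5.3 | 90.3 | 2.1 |
| Tuesday's | 2.00 | 8.8 | 88.5 | 2.9 |
| Tuesday's | 3.00 | 10.4 | 86.3 | 2.5 |
| Tuesday's | 4.00 | 11.7 | 84.9 | 3.0 |
| Tuesday's | 5.00 | 12.5 | 83.9 | 3.1 |
| Sunday's | 1.00 | 14.4 | 76.0 | 6.2 |
| Sunday's | 2.00 | 21.9 | 69.0 | 8.1 |
| Sunday's | 3.00 | 25.7 | 64.8 | 8.6 |
| Sunday's | 4.00 | 28.1 | 61.5 | 9.5 |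
| Sunday's | 5.00 | 30.1 | 59.5 | 9.4 |

(each reading ± 0.3 percentage points)

- in percentages every species weighs as the starting material in it: one spent catalyst or resting dimer counts as two
- what was read earlier has a scatter of 0.3 percentage points, one standard deviation
- steps that have been proposed: starting material + free catalyst <-> catalyst intermediate A; coupling partner + catalyst intermediate A <-> catalyst intermediate B; catalyst intermediate B <-> free catalyst + product; 2 catalyst intermediate A -> spent catalyst; 2 catalyst intermediate A <-> resting dimer

- amount of product in the flask at 5.0 min, in percent of the starting material charged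
- amount of starting material in the flask at 5.0 min, in percent of the starting material charged
- amount of spent catalyst in the flask at 5.0 min, in percent of the starting material charged
- concentration of coupling partner at 5.0 min, in M

Let Q be the catalyst charged and U the part not yet spent. The proposed death step joins two catalyst intermediate A, so its rate goes with the square of that intermediate's concentration. If that intermediate stays a steady share of U, the reciprocal of U climbs on a straight line against time t, with slope κ, and U/Q = 1/(1 + κQt).

Sunday's reading at 2.00 min leaves U = 1.98 mM, so κ = 195 L mol⁻¹ min⁻¹. I call κ the catalyst death constant, the slope of the reciprocal of U at given charges of starting material and coupling partner. Sunday's last reading gives 200 L mol⁻¹ min⁻¹, but a scatter of 0.249 mM weighs heavily on the 0.898 mM left there, so I keep the earlier value. Saturday, with about half of Sunday's starting material and less free catalyst than Sunday, reads 101 L mol⁻¹ min⁻¹ at 2.50 min, about half of Sunday's value, so I do not take κ from one charge of starting material to another, and I carry Sunday's value to the flask, which shares Sunday's charges of starting material and coupling partner, though not its free catalyst. My reckoning leaves 15.0% of the flask's catalyst unspent, which makes spent catalyst 5.94%.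

The forecast, reading “a catalyst dying second-order through intermediate A”, gives 27% product, 66.2% starting material, 5.8% spent catalyst and 0.0274 M coupling partner.

The flask gives, in the same order, 26.5%, 66.8%, 6.05% and 0.0277 M, so the forecast holds on each count.

    starting material + free catalyst ⇌ catalyst intermediate A (K = 543 L mol⁻¹, k = 2.83 L mol⁻¹ s⁻¹)
    coupling partner + catalyst intermediate A ⇌ catalyst intermediate B (K = 75.7 L mol⁻¹, k = 2.22 L mol⁻¹ s⁻¹)
    catalyst intermediate B ⇌ free catalyst + product (K = 0.270 M, k = 0.225 s⁻¹)
    2 catalyst intermediate A → spent catalyst (k = 6.55 L mol⁻¹ s⁻¹)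
    2 catalyst intermediate A ⇌ resting dimer, settled at all times (K = 57.0 L mol⁻¹)

In the flask, 13.4% of the catalyst is unspent at 5.00 min, against my 15.0%. At 0.500 min catalyst intermediate A, the resting state, is the largest unspent form at 32.8% of the catalyst charged, while spent catalyst has taken 30.5%. By 2.50 min spent catalyst holds 74.0% of the catalyst charged and the product stands at 19.9% of the starting material charged, and at 5.00 min the product stands at 26.5% with 67% of the starting material left.

For the neighbour charged with 0.014 M of free catalyst, κ leaves 0.954 mM unspent, beside the flask's 0.870 mM, and so 15.7% spent catalyst. Computed, it holds 15.8% spent catalyst and 34.4% product.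

All runs are simulated with constants of no real substance; scatter was added.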